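**Retrosynthetic overview**
1. Feature: the oxolane O1–C2(ring A)–C3(CH2OH)–C4(CH2–ring B)–C5. If C5 is raised to a lactone carbonyl, this ring is a 5-aryl butenolide that lacks one carbon at its β carbon C3 and one at its α carbon C4.
2. Target ⇒ O-benzyl ether ⇒ triol, whose C5–OH closes onto a benzylic cation at C2 ⇒ (LiAlH4, Tamao oxidation, hydrogenation) ⇒ E-benzylidene silylmethyl lactone.
3. Benzylidene lactone ⇒ (S)-5-(3,4-dimethoxyphenyl)butenolide + (i-PrO)Me2SiCH2MgCl + O-benzylvanillin. A cuprate addition makes C3–CH2Si and an aldol condensation makes C4=CH, both in one flask.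
4. Butenolide ⇒ ring-closing metathesis of the acrylate of (S)-1-(3,4-dimethoxyphenyl)prop-2-en-1-ol, which comes from vinyl Grignard addition and lipase resolution.
5. Ring order: butenolide ring (step 4), opened in step 10, oxolane ring (step 11). Stereo relay: C2 (step 2) → C3 (step 7) → C4 (step 8) → C2 written again trans to C3 (step 11).

Key step: step 7

Remark: the oxolane numbering of the target (O1, C2–C5) is used for all intermediates. Ring A is the 3,4-dimethoxyphenyl group and ring B the vanillyl arene. (Chloromethyl)(isopropoxy)dimethylsilane is taken as commercially available.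

**Step 1**
Reactants: 1 veratraldehyde; 2 vinylmagnesium bromide
Product: 3 rac-1-(3,4-dimethoxyphenyl)prop-2-en-1-ol
Conditions: 2 (1.2 equiv), THF, 0 °C; aq NH4Cl
Reagents that add atoms: vinylmagnesium bromide (2), C=C[Mg]Br
Why: Grignard 1,2-addition to a non-enolisable aromatic aldehyde should be clean; the carbinol centre (later C2) forms as the racemate and is sorted in step 2.

**Step 2**
Reactants: 3 rac-1-(3,4-dimethoxyphenyl)prop-2-en-1-ol
Product: 4 (S)-1-(3,4-dimethoxyphenyl)prop-2-en-1-ol
Conditions: Novozym 435 (immobilised Candida antarctica lipase B), vinyl acetate (3 equiv), MTBE, 30 °C, stopped just past half conversion; chromatography on Et3N-washed silica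
Reagents that add atoms: none
Why: Lipase-catalysed kinetic resolution by irreversible transesterification: by the empirical size rule for this enzyme (aryl large, vinyl medium) the R alcohol should be acetylated, leaving the S alcohol, which already holds the C2 configuration of the target and is separated from the acetate.

**Step 3**
Reactants: 4 (S)-1-(3,4-dimethoxyphenyl)prop-2-en-1-ol; 5 acryloyl chloride
Product: 6 (S)-1-(3,4-dimethoxyphenyl)prop-2-en-1-yl prop-2-enoate
Conditions: 5 (1.3 equiv), Et3N (1.6 equiv), DMAP (5 mol %), CH2Cl2, −20 → 0 °C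
Reagents that add atoms: acryloyl chloride (5), C=CC(Cl)=O
Why: O-acylation of a secondary alcohol by an acid chloride under amine base breaks no bond at the stereocentre, and low temperature with no acid present should keep the benzylic allylic ester from ionising.

**Step 4**
Reactants: 6 (S)-1-(3,4-dimethoxyphenyl)prop-2-en-1-yl prop-2-enoate
Product: 7 (S)-5-(3,4-dimethoxyphenyl)furan-2(5H)-one
Conditions: second-generation Grubbs catalyst RuCl2(=CHPh)(PCy3)(SIMes) (5 mol %), CH2Cl2 (0.01 M), reflux
Reagents that add atoms: none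
Why: Ring-closing metathesis of an allyl acrylate, for which the carbene-ligated ruthenium catalyst is active enough to engage the electron-poor acrylate; loss of ethene drives the five-membered closure and the neutral medium leaves the base-sensitive C2–H centre alone.

**Step 5**
Reactants: 8 vanillin; 9 benzyl bromide
Product: 10 4-(benzyloxy)-3-methoxybenzaldehyde
Conditions: 9 (1.1 equiv), K2CO3 (1.5 equiv), DMF, rt → 50 °C
Reagents that add atoms: benzyl bromide (9), BrCc1ccccc1
Why: Williamson ether synthesis on the acidic phenol; the benzyl group masks the one proton that would quench the enolate of step 7 and should withstand steps 7 to 11.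

**Step 6**
Reactants: 11 (chloromethyl)(isopropoxy)dimethylsilane
Product: 12 {[isopropoxy(dimethyl)silyl]methyl}magnesium chloride (titrated THF solution)
Conditions: Mg turnings (1.1 equiv, activated by a drop of BrCH2CH2Br), THF, 45 °C → rt
Reagents that add atoms: magnesium, [Mg]
Why: Grignard formation from an α-silyl alkyl chloride; the branched isopropoxy group shields silicon well enough that the reagent should not attack its own Si–O bond.

**Step 7**
Reactants: 7 (S)-5-(3,4-dimethoxyphenyl)furan-2(5H)-one; 12 {[isopropoxy(dimethyl)silyl]methyl}magnesium chloride; 10 4-(benzyloxy)-3-methoxybenzaldehyde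
Product: 16 (4S,5S,E)-3-[4-(benzyloxy)-3-methoxybenzylidene]-5-(3,4-dimethoxyphenyl)-4-{[isopropoxy(dimethyl)silyl]methyl}oxolan-2-one, via magnesium enolate 13 (not isolated), via magnesium aldolate 14 (not isolated), via aldol acetate 15 (not isolated)
Conditions: 12 (1.3 equiv), CuBr·SMe2 (20 mol %), THF, −78 °C, slow addition of 7; 10 (1.5 equiv), −78 → −40 °C; Ac2O (3 equiv), −40 → 0 °C; DBU (4 equiv), 0 °C → rt; pH 7 buffer
Reagents that add atoms: {[isopropoxy(dimethyl)silyl]methyl}magnesium chloride (12), CC(C)O[Si](C)(C)C[Mg]Cl; 4-(benzyloxy)-3-methoxybenzaldehyde (10), COc1cc(C=O)ccc1OCc1ccccc1; acetic anhydride, CC(=O)OC(C)=O (its acetyl group is held only in 15)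
Why: Transmetalation of 12 to CuBr·SMe2 gives a magnesiocuprate of monovalent copper that binds the C3=C4 bond of 7 and, by addition at β carbon C3 and reductive elimination, forms the C3–CH2Si bond and enolate 13; 13 attacks aldehyde 10 through C4 to give aldolate 14, Ac2O converts this into acetate 15, and DBU expels acetate by an E1cB path to leave benzylidene lactone 16. The closest known reaction type is the copper-catalysed conjugate addition of Grignard reagents to 5-substituted butenolides with aldol trapping of the enolate and dehydration to the α-alkylidene lactone. No ring is closed; two skeletal bonds (C3–CH2 and C4–CH) are made. The only lasting new stereocentre, C3, is controlled by ring A on the neighbouring C2, which covers one face of the flat butenolide so that copper delivers the silylmethyl group anti to it (2,3-trans, 4S in lactone numbering), while the C4 and carbinol centres of 14 and 15 vanish in the elimination. The step needs 1,4-addition to win over 1,2-addition and over removal of the acidic C2–H, which the soft cuprate, the low temperature and the slow addition of 7 to the reagent (so that enolate and unreacted butenolide do not meet) should secure. The E geometry follows because both carbinol epimers pass through the same enolate and ring B settles trans to the lactone carbonyl.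

**Step 8**
Reactants: 16 (4S,5S,E)-benzylidene lactone
Product: 17 (3R,4S,5S)-3-[4-(benzyloxy)-3-methoxybenzyl]-5-(3,4-dimethoxyphenyl)-4-{[isopropoxy(dimethyl)silyl]methyl}oxolan-2-one
Conditions: H2 (40 bar), RhCl(PPh3)3 (10 mol %), toluene/i-PrOH, 50 °C
Reagents that add atoms: none
Why: Homogeneous hydrogenation with the Wilkinson complex of monovalent rhodium, run under pressure because the alkene is trisubstituted: allylic 1,3-strain with ring B holds the C3 silylmethyl group pseudoaxial over one face, so syn addition of H2 should come from the other face and place the C4 benzyl group cis to the C3 substituent, while the benzyl ether and the benzylic C2–O1 bond, both at risk on heterogeneous palladium, stay intact.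

**Step 9**
Reactants: 17 saturated silylmethyl lactone
Product: 18 (3R,4R,5S)-3-[4-(benzyloxy)-3-methoxybenzyl]-5-(3,4-dimethoxyphenyl)-4-(hydroxymethyl)oxolan-2-one
Conditions: KF (4 equiv), KHCO3 (4 equiv), 30 % aq H2O2 (12 equiv), THF/MeOH, rt
Reagents that add atoms: hydrogen peroxide, OO
Why: Tamao oxidation: fluoride-activated silicon takes up hydroperoxide and the CH2 group migrates from Si to O, which unmasks the C3 hydroxymethyl group, and the bicarbonate buffer should be too weak to enolise the lactone at C4.

**Step 10**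
Reactants: 18 hydroxymethyl lactone
Product: 19 (1S,2R,3R)-3-[4-(benzyloxy)-3-methoxybenzyl]-1-(3,4-dimethoxyphenyl)-2-(hydroxymethyl)butane-1,4-diol
Conditions: LiAlH4 (3 equiv), THF, 0 °C → rt; Rochelle salt work-up
Reagents that add atoms: none
Why: Hydride reduction of a lactone to the diol touches no stereocentre, and any acyl migration from O1 to the new primary hydroxyl during step 9 is harmless because either lactone is reduced to the same triol.

**Step 11**
Reactants: 19 triol
Product: 20 [(2S,3R,4R)-4-[4-(benzyloxy)-3-methoxybenzyl]-2-(3,4-dimethoxyphenyl)oxolan-3-yl]methanol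
Conditions: camphor-10-sulfonic acid (10 mol %), CH2Cl2 (0.01 M), 0 °C; Et3N quench
Reagents that add atoms: none
Why: Acid-catalysed SN1 cyclodehydration: only the C2 hydroxyl, benzylic to electron-rich ring A, ionises and the C5 hydroxyl captures the planar cation in a 5-exo-trig closure (the C3 CH2OH could only give a strained oxetane), so the C2 configuration is erased and written again, with ring A settling trans to the C3 substituent under kinetic and, since closure is reversible, thermodynamic control, which restores 2S.

**Step 12**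
Reactants: 20 O-benzyl ether of the target
Product: 21 4-{[(3R,4R,5S)-5-(3,4-dimethoxyphenyl)-4-(hydroxymethyl)oxolan-3-yl]methyl}-2-methoxyphenol (target, 2S,3R,4R in oxolane numbering)
Conditions: H2 (1 atm), Pd/C (10 wt % Pd on carbon, 5 mol %), EtOAc, rt, stopped at full conversion of 20
Reagents that add atoms: none
Why: Catalytic hydrogenolysis of an aryl benzyl ether on zerovalent palladium in a neutral aprotic solvent is much faster than cleavage of the benzylic C2–O1 bond of the oxolane, so no stereocentre is touched.

**Compound list**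
1 | veratraldehyde (3,4-dimethoxybenzaldehyde) | COc1ccc(C=O)cc1OC | starting material
2 | vinylmagnesium bromide | C=C[Mg]Br | starting material
3 | rac-1-(3,4-dimethoxyphenyl)prop-2-en-1-ol | C=CC(O)c1ccc(OC)c(OC)c1 | intermediate
4 | (S)-1-(3,4-dimethoxyphenyl)prop-2-en-1-ol | C=C[C@H](O)c1ccc(OC)c(OC)c1 | intermediate
5 | acryloyl chloride | C=CC(Cl)=O | starting material
6 | (S)-1-(3,4-dimethoxyphenyl)prop-2-en-1-yl prop-2-enoate | C=CC(=O)O[C@@H](C=C)c1ccc(OC)c(OC)c1 | intermediate
7 | (S)-5-(3,4-dimethoxyphenyl)furan-2(5H)-one | O=C1C=C[C@@H](c2ccc(OC)c(OC)c2)O1 | intermediate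
8 | vanillin | COc1cc(C=O)ccc1O | starting material
9 | benzyl bromide | BrCc1ccccc1 | starting material
10 | 4-(benzyloxy)-3-methoxybenzaldehyde | COc1cc(C=O)ccc1OCc1ccccc1 | intermediate
11 | (chloromethyl)(isopropoxy)dimethylsilane | CC(C)O[Si](C)(C)CCl | starting material
12 | {[isopropoxy(dimethyl)silyl]methyl}magnesium chloride | CC(C)O[Si](C)(C)C[Mg]Cl | intermediate
13 | chloromagnesium (4S,5S)-5-(3,4-dimethoxyphenyl)-4-{[isopropoxy(dimethyl)silyl]methyl}-4,5-dihydrofuran-2-olate | Cl[Mg]OC1=C[C@H](C[Si](C)(C)OC(C)C)[C@@H](c2ccc(OC)c(OC)c2)O1 | intermediate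
14 | chloromagnesium [4-(benzyloxy)-3-methoxyphenyl][(3R,4S,5S)-5-(3,4-dimethoxyphenyl)-4-{[isopropoxy(dimethyl)silyl]methyl}-2-oxooxolan-3-yl]methanolate (both carbinol epimers) | O=C1O[C@H](c2ccc(OC)c(OC)c2)[C@@H](C[Si](C)(C)OC(C)C)[C@@H]1C(O[Mg]Cl)c3ccc(OCc4ccccc4)c(OC)c3 | intermediate
15 | [4-(benzyloxy)-3-methoxyphenyl][(3R,4S,5S)-5-(3,4-dimethoxyphenyl)-4-{[isopropoxy(dimethyl)silyl]methyl}-2-oxooxolan-3-yl]methyl acetate (both carbinol epimers) | O=C1O[C@H](c2ccc(OC)c(OC)c2)[C@@H](C[Si](C)(C)OC(C)C)[C@@H]1C(OC(C)=O)c3ccc(OCc4ccccc4)c(OC)c3 | intermediate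
16 | (4S,5S,E)-3-[4-(benzyloxy)-3-methoxybenzylidene]-5-(3,4-dimethoxyphenyl)-4-{[isopropoxy(dimethyl)silyl]methyl}oxolan-2-one | O=C1O[C@H](c2ccc(OC)c(OC)c2)[C@@H](C[Si](C)(C)OC(C)C)/C1=C\c3ccc(OCc4ccccc4)c(OC)c3 | intermediate
17 | (3R,4S,5S)-3-[4-(benzyloxy)-3-methoxybenzyl]-5-(3,4-dimethoxyphenyl)-4-{[isopropoxy(dimethyl)silyl]methyl}oxolan-2-one | O=C1O[C@H](c2ccc(OC)c(OC)c2)[C@@H](C[Si](C)(C)OC(C)C)[C@H]1Cc3ccc(OCc4ccccc4)c(OC)c3 | intermediate
18 | (3R,4R,5S)-3-[4-(benzyloxy)-3-methoxybenzyl]-5-(3,4-dimethoxyphenyl)-4-(hydroxymethyl)oxolan-2-one | O=C1O[C@H](c2ccc(OC)c(OC)c2)[C@@H](CO)[C@H]1Cc3ccc(OCc4ccccc4)c(OC)c3 | intermediate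
19 | (1S,2R,3R)-3-[4-(benzyloxy)-3-methoxybenzyl]-1-(3,4-dimethoxyphenyl)-2-(hydroxymethyl)butane-1,4-diol | O[C@H](c1ccc(OC)c(OC)c1)[C@@H](CO)[C@H](CO)Cc2ccc(OCc3ccccc3)c(OC)c2 | intermediate
20 | [(2S,3R,4R)-4-[4-(benzyloxy)-3-methoxybenzyl]-2-(3,4-dimethoxyphenyl)oxolan-3-yl]methanol | COc1cc(C[C@H]2CO[C@H](c3ccc(OC)c(OC)c3)[C@H]2CO)ccc1OCc4ccccc4 | intermediate
21 | 4-{[(3R,4R,5S)-5-(3,4-dimethoxyphenyl)-4-(hydroxymethyl)oxolan-3-yl]methyl}-2-methoxyphenol | COc1cc(C[C@H]2CO[C@H](c3ccc(OC)c(OC)c3)[C@H]2CO)ccc1O | target

Total step count: 12. Longest linear sequence: 10 (steps 1–4 and 7–12).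

**Steps most likely to fail**

**Step 7.**
- What may go wrong: transfer of the silylmethyl group from copper may be slow. The basic reagent could then remove the acidic C2–H, which would cost enantiopurity and let the alkene drift into conjugation with ring A. The aldolate may also revert or exchange onto silicon before it is acetylated.
- Fallback: make the two bonds in separate operations. It sets out from 7 and comes back at 16.
- 12 (2.2 equiv), CuBr·SMe2 (1.1 equiv) and Me3SiCl (2 equiv) in THF at −78 °C should speed the addition under almost non-basic conditions and trap the adduct as trimethylsilyl ketene acetal F1.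
- A pH 7 work-up hydrolyses this to the isolable saturated lactone F2.
- LDA (THF, −78 °C) converts F2 into lithium enolate F3, and aldehyde 10 gives lithium aldolate F4.
- Ac2O then gives 15, and DBU returns to the route at 16.

**Step 8.**
- What may go wrong: the bulky rhodium centre may bind the hindered, aryl-conjugated trisubstituted alkene too slowly. Ring A, which sits on the face that must receive hydrogen, may also erode the facial bias.
- Fallback: replace H2 addition by conjugate hydride delivery followed by a separate protonation. It sets out from 16 and comes back at 17.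
- Cu(OAc)2·H2O (5 mol %), 1,2-bis(diphenylphosphino)benzene, polymethylhydrosiloxane and t-BuOH in toluene at rt generate a copper hydride that adds hydride to the benzylidene carbon.
- The enolate is protonated at C4 on the face away from the C3 silylmethyl group. The stereo-determining event thus moves from the exocyclic alkene to C4 itself, next to the controlling centre.
- No compound outside the list is made (F0).

**Step 11.**
- What may go wrong: ionisation at C2 may be followed by irreversible Friedel–Crafts capture by electron-rich ring B (six-membered carbocycle) instead of by the C5 hydroxyl. Closure may also be incompletely trans-selective.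
- Fallback: never ionise C2, and form O1–C5 by SN2 displacement while the hydroxymethyl group is still masked as the silane. It sets out from 17 and comes back at 20.
- LiAlH4 (Et2O, 0 °C → rt) reduces the lactone and turns Si–Oi-Pr into Si–H, giving hydrosilane diol F5.
- TsCl (1.05 equiv), pyridine and DMAP at 0 °C sulfonylate only the primary C5 hydroxyl, giving primary tosylate F6.
- On warming to 40 °C this closes by 5-exo-tet attack of the C2 hydroxyl, with retention at C2, to oxolane hydrosilane F7.
- Tamao oxidation of the Si–H silane (KF, KHCO3, H2O2, THF/MeOH) rejoins the route at 20.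

**Further compounds**
F1 | step 7 | {[(4S,5S)-5-(3,4-dimethoxyphenyl)-4-{[isopropoxy(dimethyl)silyl]methyl}-4,5-dihydrofuran-2-yl]oxy}trimethylsilane | C[Si](C)(C)OC1=C[C@H](C[Si](C)(C)OC(C)C)[C@@H](c2ccc(OC)c(OC)c2)O1
F2 | step 7 | (4S,5S)-5-(3,4-dimethoxyphenyl)-4-{[isopropoxy(dimethyl)silyl]methyl}oxolan-2-one | O=C1C[C@H](C[Si](C)(C)OC(C)C)[C@@H](c2ccc(OC)c(OC)c2)O1
F3 | step 7 | lithium (4S,5S)-5-(3,4-dimethoxyphenyl)-4-{[isopropoxy(dimethyl)silyl]methyl}-4,5-dihydrofuran-2-olate | [Li]OC1=C[C@H](C[Si](C)(C)OC(C)C)[C@@H](c2ccc(OC)c(OC)c2)O1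
F4 | step 7 | lithium [4-(benzyloxy)-3-methoxyphenyl][(3R,4S,5S)-5-(3,4-dimethoxyphenyl)-4-{[isopropoxy(dimethyl)silyl]methyl}-2-oxooxolan-3-yl]methanolate (both carbinol epimers) | O=C1O[C@H](c2ccc(OC)c(OC)c2)[C@@H](C[Si](C)(C)OC(C)C)[C@@H]1C(O[Li])c3ccc(OCc4ccccc4)c(OC)c3
F0 | step 8 | none | none
F5 | step 11 | (1S,2S,3R)-3-[4-(benzyloxy)-3-methoxybenzyl]-1-(3,4-dimethoxyphenyl)-2-[(dimethylsilyl)methyl]butane-1,4-diol | O[C@H](c1ccc(OC)c(OC)c1)[C@@H](C[SiH](C)C)[C@H](CO)Cc2ccc(OCc3ccccc3)c(OC)c2
F6 | step 11 | (2R,3S,4S)-2-[4-(benzyloxy)-3-methoxybenzyl]-4-(3,4-dimethoxyphenyl)-3-[(dimethylsilyl)methyl]-4-hydroxybutyl 4-methylbenzenesulfonate | O[C@H](c1ccc(OC)c(OC)c1)[C@@H](C[SiH](C)C)[C@H](COS(=O)(=O)c2ccc(C)cc2)Cc3ccc(OCc4ccccc4)c(OC)c3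
F7 | step 11 | {[(2S,3S,4R)-4-[4-(benzyloxy)-3-methoxybenzyl]-2-(3,4-dimethoxyphenyl)oxolan-3-yl]methyl}dimethylsilane | COc1cc(C[C@H]2CO[C@H](c3ccc(OC)c(OC)c3)[C@H]2C[SiH](C)C)ccc1OCc4ccccc4
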